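**Plan**
- The C15 dihydrochalcone core is bought intact as phloretin; the retrosynthesis first cuts the two O–C(CH3)2 bonds of the pyran rings, then the two aryl–CH2 bonds (back to aryl 1,1-dimethylallyl ethers), then the two ether O–C bonds and two benzyl caps.
- Forward: etherify O4 (ring B) and O4' (ring A) with one C5 unit each, cap O2'/O6' as benzyl ethers, semi-hydrogenate, and let a double Claisen shift move each C5 unit to the ortho carbon.
- One acid-catalysed event, copying the presumed prenyl-cyclase step of the biosynthesis, then closes both 2,2-dimethylchroman rings at once; hydrogenolysis removes the benzyl caps.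
- Enabling feature: in each arene a free phenolic oxygen (O4 of ring B, O4' of ring A) sits ortho to a 3-methylbut-2-enyl chain whose far alkene carbon is tertiary, so O–C(CH3)2 closure gives a six-membered pyran; O2' and O6' of ring A are blocked, so the ring-A pyran oxygen must be the one para to the ketone.
- Stereochemistry: none to set; the target has no stereocentre (each C2 carries two methyl groups).

Key step: step 5

Remark: phloretin and 3-chloro-3-methylbut-1-yne are taken as commercial materials.

**Step 1**
Reactants: 1 phloretin; 2 3-chloro-3-methylbut-1-yne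
Product: 3 1-{2,6-dihydroxy-4-[(2-methylbut-3-yn-2-yl)oxy]phenyl}-3-{4-[(2-methylbut-3-yn-2-yl)oxy]phenyl}propan-1-one
Conditions: 2 (2.3 equiv), DBU (2.5 equiv), CuCl2 (1 mol%), MeCN, 0 °C to rt
Reagents that add atoms: 3-chloro-3-methylbut-1-yne (2), CC(C)(Cl)C#C
Why: Copper-catalysed O-alkylation of phenoxides with a tertiary propargylic chloride (Williamson-type etherification via a copper acetylide) should select the unhindered O4 and O4', because O2' and O6' are flanked by and hydrogen-bonded to the ketone, and it places one C5 unit on each oxygen that is to become a pyran oxygen.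

**Step 2**
Reactants: 3 bis(propargylic ether) diol; 4 benzyl bromide
Product: 5 1-{2,6-bis(benzyloxy)-4-[(2-methylbut-3-yn-2-yl)oxy]phenyl}-3-{4-[(2-methylbut-3-yn-2-yl)oxy]phenyl}propan-1-one
Conditions: BnBr (2.6 equiv), K2CO3 (4 equiv), Bu4NI (cat.), DMF, 60 °C
Reagents that add atoms: benzyl bromide (4), BrCc1ccccc1
Why: Williamson etherification under forcing carbonate/DMF conditions should benzylate both ketone-flanked hydroxyls, blocking O2' and O6' so that only O4' can later close the ring-A pyran.

**Step 3**
Reactants: 5 dibenzyl bis(propargylic ether)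
Product: 6 1-{2,6-bis(benzyloxy)-4-[(2-methylbut-3-en-2-yl)oxy]phenyl}-3-{4-[(2-methylbut-3-en-2-yl)oxy]phenyl}propan-1-one
Conditions: H2 (1 atm, stopped after 2 equiv), Pd/CaCO3 poisoned with Pb(OAc)2, quinoline, EtOAc, rt
Reagents that add atoms: none
Why: Lindlar semi-hydrogenation should stop at the vinyl stage, since the poisoned palladium reduces terminal alkynes much faster than alkenes and neither cleaves benzyl ethers nor reduces the aryl ketone.

**Step 4**
Reactants: 6 dibenzyl bis(1,1-dimethylallyl ether)
Product: 7 1-[2,6-bis(benzyloxy)-4-hydroxy-3-(3-methylbut-2-en-1-yl)phenyl]-3-[4-hydroxy-3-(3-methylbut-2-en-1-yl)phenyl]propan-1-one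
Conditions: PhNEt2, 140 °C, argon
Reagents that add atoms: none
Why: A twofold aromatic Claisen rearrangement ([3,3]-sigmatropic shift, then tautomerization) should deliver one 3-methylbut-2-enyl group intramolecularly to the carbon ortho to each ether oxygen; the two ortho sites of each ring (C3'/C5' of ring A, C3/C5 of ring B) are equivalent by symmetry, so only one product can form.

**Step 5**
Reactants: 7 dibenzyl bis(ortho-prenyl) diphenol
Product: 9 1-[5,7-bis(benzyloxy)-2,2-dimethyl-3,4-dihydro-2H-chromen-6-yl]-3-(2,2-dimethyl-3,4-dihydro-2H-chromen-6-yl)propan-1-one, via ring-B mono-chroman 8 (not isolated)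
Conditions: p-TsOH·H2O (20 mol%), toluene (0.02 M), 70 °C
Reagents that add atoms: none
Why: The acid should protonate each trisubstituted side-chain alkene in the Markovnikov sense to a tertiary carbocation (or tight ion pair) that is captured by the phenolic oxygen ortho to the chain, forming the O–C(CH3)2 bond and returning the proton, so the step is a catalytic, fully atom-economic double isomerization. The closest known reaction type is the acid-catalysed intramolecular hydroalkoxylation (cycloisomerization) of ortho-prenylphenols to 2,2-dimethylchromans, the laboratory counterpart of the cyclase step presumed in the biosynthesis of pyrano-dihydrochalcones. Each pyran ring closes in the 6-endo-trig mode, the 5-exo alternative to a dihydrobenzofuran being disfavoured because it would need attack at the secondary alkene carbon. No stereocentre is created, since each new quaternary carbon carries two methyl groups. The selectivity needed is regiochemical on ring A, where the C3' side chain lies between O2' and O4'; it is secured because O2' and O6' are benzyl ethers, leaving only O4' (para to the ketone) to cyclize, while ring B has a single ortho hydroxyl and, being the less conjugated phenol, should close first (8), either order converging on 9. High dilution and a catalytic acid loading should keep intermolecular Friedel–Crafts alkylation at the free C5'–H position and benzyl ether cleavage from competing.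

**Step 6**
Reactants: 9 dibenzyl bis-chroman
Product: 10 1-(5,7-dihydroxy-2,2-dimethyl-3,4-dihydro-2H-chromen-6-yl)-3-(2,2-dimethyl-3,4-dihydro-2H-chromen-6-yl)propan-1-one
Conditions: H2 (1 atm), Pd/C (10 wt%), EtOAc–MeOH, rt
Reagents that add atoms: none
Why: Hydrogenolysis of benzyl aryl ethers over palladium on carbon should free both phenols under neutral conditions that leave the chroman ethers and the doubly ortho-oxygenated, hydrogen-bonded aryl ketone untouched.

**Compound list**
1 | phloretin, 3-(4-hydroxyphenyl)-1-(2,4,6-trihydroxyphenyl)propan-1-one | O=C(CCc1ccc(O)cc1)c1c(O)cc(O)cc1O | starting material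
2 | 3-chloro-3-methylbut-1-yne | CC(C)(Cl)C#C | starting material
3 | 1-{2,6-dihydroxy-4-[(2-methylbut-3-yn-2-yl)oxy]phenyl}-3-{4-[(2-methylbut-3-yn-2-yl)oxy]phenyl}propan-1-one | C#CC(C)(C)Oc1ccc(CCC(=O)c2c(O)cc(OC(C)(C)C#C)cc2O)cc1 | intermediate
4 | benzyl bromide | BrCc1ccccc1 | starting material
5 | 1-{2,6-bis(benzyloxy)-4-[(2-methylbut-3-yn-2-yl)oxy]phenyl}-3-{4-[(2-methylbut-3-yn-2-yl)oxy]phenyl}propan-1-one | C#CC(C)(C)Oc1ccc(CCC(=O)c2c(OCc3ccccc3)cc(OC(C)(C)C#C)cc2OCc2ccccc2)cc1 | intermediate
6 | 1-{2,6-bis(benzyloxy)-4-[(2-methylbut-3-en-2-yl)oxy]phenyl}-3-{4-[(2-methylbut-3-en-2-yl)oxy]phenyl}propan-1-one | C=CC(C)(C)Oc1ccc(CCC(=O)c2c(OCc3ccccc3)cc(OC(C)(C)C=C)cc2OCc2ccccc2)cc1 | intermediate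
7 | 1-[2,6-bis(benzyloxy)-4-hydroxy-3-(3-methylbut-2-en-1-yl)phenyl]-3-[4-hydroxy-3-(3-methylbut-2-en-1-yl)phenyl]propan-1-one | CC(C)=CCc1cc(CCC(=O)c2c(OCc3ccccc3)cc(O)c(CC=C(C)C)c2OCc2ccccc2)ccc1O | intermediate
8 | ring-B mono-chroman, 1-[2,6-bis(benzyloxy)-4-hydroxy-3-(3-methylbut-2-en-1-yl)phenyl]-3-(2,2-dimethyl-3,4-dihydro-2H-chromen-6-yl)propan-1-one (not isolated) | CC1(C)CCc2cc(CCC(=O)c3c(OCc4ccccc4)cc(O)c(CC=C(C)C)c3OCc3ccccc3)ccc2O1 | intermediate
9 | 1-[5,7-bis(benzyloxy)-2,2-dimethyl-3,4-dihydro-2H-chromen-6-yl]-3-(2,2-dimethyl-3,4-dihydro-2H-chromen-6-yl)propan-1-one | CC1(C)CCc2cc(CCC(=O)c3c(OCc5ccccc5)cc4c(c3OCc3ccccc3)CCC(C)(C)O4)ccc2O1 | intermediate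
10 | 1-(5,7-dihydroxy-2,2-dimethyl-3,4-dihydro-2H-chromen-6-yl)-3-(2,2-dimethyl-3,4-dihydro-2H-chromen-6-yl)propan-1-one (achiral) | CC1(C)CCc2cc(CCC(=O)c3c(O)cc4c(c3O)CCC(C)(C)O4)ccc2O1 | target

**Step count and risks**
Total step count: 6. Longest linear sequence: 6.

Steps most likely to fail:

1. Step 1. The hindered tertiary alkylation may select poorly among the four hydroxyls, alkylate ring A at carbon, or lose to elimination of the chloride. The fallback sets out from 1 and comes back at 7, replacing the tertiary electrophile by a primary one and installing the gem-dimethyl end later by metathesis. Allyl bromide (2.1 equiv), K2CO3, acetone, reflux should give 3-[4-(allyloxy)phenyl]-1-[4-(allyloxy)-2,6-dihydroxyphenyl]propan-1-one F1. BnBr, K2CO3, DMF, 60 °C should give 3-[4-(allyloxy)phenyl]-1-[4-(allyloxy)-2,6-bis(benzyloxy)phenyl]propan-1-one F2. A double aromatic Claisen rearrangement in PhNEt2 at 190 °C should give 1-[3-allyl-2,6-bis(benzyloxy)-4-hydroxyphenyl]-3-(3-allyl-4-hydroxyphenyl)propan-1-one F3. Cross-metathesis with excess 2-methylbut-2-ene and the second-generation Grubbs catalyst RuCl2(=CHPh)(PCy3)(H2IMes) in CH2Cl2 at 40 °C should then give 7.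

2. Step 5. The acid may remove or shift a benzyl group before ring closure, which would unlock O2'/O6' and erode the ring-A regiochemistry, or the cation may alkylate a second molecule. The fallback sets out from 7 and comes back at 9, using a non-acidic electrophile-induced closure. PhSeCl (2.2 equiv), K2CO3, CH2Cl2, −78 °C should effect a double 6-endo selenoetherification to 1-[5,7-bis(benzyloxy)-2,2-dimethyl-3-(phenylselanyl)-3,4-dihydro-2H-chromen-6-yl]-3-[2,2-dimethyl-3-(phenylselanyl)-3,4-dihydro-2H-chromen-6-yl]propan-1-one F5, as a mixture of diastereomers at the two selenium-bearing carbons. Radical deselenation with Bu3SnH, AIBN (cat.), toluene, 90 °C should erase both centres and give 9.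

3. Step 4. The tertiary allyl ethers may fragment thermally (loss of isoprene, returning the phenols) faster than they rearrange. The fallback sets out from 5 and comes back at 10, using the alkyne oxidation level and omitting the semi-hydrogenation. Heating 5 in PhNEt2 at 190 °C should trigger a double propargyl Claisen rearrangement, [1,5]-hydrogen shift and oxa-6π electrocyclization to 1-[5,7-bis(benzyloxy)-2,2-dimethyl-2H-chromen-6-yl]-3-(2,2-dimethyl-2H-chromen-6-yl)propan-1-one F4. H2 (1 atm), Pd/C, EtOAc–MeOH, rt should then saturate both chromene double bonds and cleave both benzyl ethers to give 10.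

**Further compounds**
F1 | step 1 | 3-[4-(allyloxy)phenyl]-1-[4-(allyloxy)-2,6-dihydroxyphenyl]propan-1-one | C=CCOc1ccc(CCC(=O)c2c(O)cc(OCC=C)cc2O)cc1
F2 | step 1 | 3-[4-(allyloxy)phenyl]-1-[4-(allyloxy)-2,6-bis(benzyloxy)phenyl]propan-1-one | C=CCOc1ccc(CCC(=O)c2c(OCc3ccccc3)cc(OCC=C)cc2OCc2ccccc2)cc1
F3 | step 1 | 1-[3-allyl-2,6-bis(benzyloxy)-4-hydroxyphenyl]-3-(3-allyl-4-hydroxyphenyl)propan-1-one | C=CCc1cc(CCC(=O)c2c(OCc3ccccc3)cc(O)c(CC=C)c2OCc2ccccc2)ccc1O
F4 | step 4 | 1-[5,7-bis(benzyloxy)-2,2-dimethyl-2H-chromen-6-yl]-3-(2,2-dimethyl-2H-chromen-6-yl)propan-1-one | CC1(C)C=Cc2cc(CCC(=O)c3c(OCc5ccccc5)cc4c(c3OCc3ccccc3)C=CC(C)(C)O4)ccc2O1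
F5 | step 5 | 1-[5,7-bis(benzyloxy)-2,2-dimethyl-3-(phenylselanyl)-3,4-dihydro-2H-chromen-6-yl]-3-[2,2-dimethyl-3-(phenylselanyl)-3,4-dihydro-2H-chromen-6-yl]propan-1-one (mixture of diastereomers) | CC1(C)Oc2ccc(CCC(=O)c3c(OCc5ccccc5)cc4OC(C)(C)C([Se]c5ccccc5)Cc4c3OCc3ccccc3)cc2CC1[Se]c1ccccc1
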